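**Retrosynthetic overview**
- The target is cut at the C18 ester and the C15 acid into methyl (13S)-18-hydroxy-ent-labd-8(17)-en-15-oate and (E)-4-acetoxycinnamic acid.
- Key step: ring A, the quaternary C4 and the C18–O bond are made together by an intramolecular nitrile oxide–alkene [3+2] cycloaddition onto an isopropenyl group. The isoxazoline is then opened, the C3 carbonyl removed and C8 methylenated.
- The cycloaddition precursor is a cyclohexanone (ring B) obtained by acetolytic opening of the cyclobutane of a verbenone-derived nopinone; the CMe2 bridge becomes the isopropenyl group (C4, C18, C19).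
- The nopinone comes from (1S)-(−)-verbenone (supplies C5 and controls C10) by cuprate addition of the C1–C3 chain and enolate alkylation with a C11–C16 iodide made from methyl hydrogen (R)-3-methylglutarate (supplies C13).
- Ring order: ring B is the six-membered ring of verbenone (bought); ring A is closed by the cycloaddition; the isoxazoline ring is transient.

Assumption: verbenone and the half ester are used at ≥98% ee (commercial verbenone is often of lower ee, so that grade must be specified or made from (−)-α-pinene of that quality); locants C1–C20 below are labdane numbering of the target.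

**Step 1**
Reactants: 1 (1S,5S)-(−)-verbenone; 2 (3-bromopropoxy)(tert-butyl)dimethylsilane
Product: 4 (1S,4R,5R)-4-{3-[(tert-butyldimethylsilyl)oxy]propyl}-4,6,6-trimethyl-2-(trimethylsilyloxy)bicyclo[3.1.1]hept-2-ene (new chain anti to the CMe2 bridge), via Grignard reagent 3 (not isolated)
Conditions: 2, Mg, THF; then CuBr·SMe2 (10 mol%), TMSCl, HMPA, 1, THF, −78 → −40 °C
Reagents that add atoms: chlorotrimethylsilane, C[Si](C)(C)Cl
Why: Copper-catalysed, TMSCl-accelerated conjugate addition to the β,β-disubstituted enone occurs on the face opposite the CMe2 bridge, which sets the quaternary C10 with its methyl cis to the future C4 unit, and the enolate is trapped as the silyl enol ether.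

**Step 2**
Reactants: 5 methyl hydrogen (R)-3-methylglutarate
Product: 7 (S)-4-methyltetrahydro-2H-pyran-2-one, via hydroxy acid 6 (not isolated)
Conditions: LiBH4, THF, 0 → 50 °C; then 2 M HCl, rt
Reagents that add atoms: none
Why: Chemoselective hydride reduction of the ester in the presence of the lithium carboxylate, then acid-induced lactonisation; the bought stereocentre (future C13) is not touched.

**Step 3**
Reactants: 7 (S)-4-methyltetrahydro-2H-pyran-2-one
Product: 9 methyl (R)-5-iodo-3-methylpentanoate, via silyl ester 8 (not isolated)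
Conditions: TMSI, CH2Cl2, rt; then MeOH, rt → 50 °C
Reagents that add atoms: iodotrimethylsilane, C[Si](C)(C)I; methanol, CO
Why: Silyl-assisted SN2 opening of the lactone by iodide at the primary O–CH2 carbon, then HI-catalysed Fischer esterification when methanol is added; the stereocentre is remote from both events.

**Step 4**
Reactants: 4 silyl enol ether; 9 methyl (R)-5-iodo-3-methylpentanoate
Product: 11 methyl (3S)-5-[(1S,3R,4R,5R)-4-{3-[(tert-butyldimethylsilyl)oxy]propyl}-4,6,6-trimethyl-2-oxobicyclo[3.1.1]hept-3-yl]-3-methylpentanoate (major epimer, side chain anti to the CMe2 bridge), via lithium enolate 10 (not isolated)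
Conditions: MeLi, THF, 0 °C; then 9, DMPU, −78 → 0 °C
Reagents that add atoms: none
Why: The regiospecific lithium enolate released from the silyl enol ether is C-alkylated by the primary iodide (SN2 enolate alkylation); the other α-carbon is a bridgehead, and the new centre (C9), formed mainly anti to the bridge, is reset in step 6.

**Step 5**
Reactants: 11 alkylated nopinone
Product: 12 methyl (3S)-5-[(1R,5R,6R)-2-acetoxy-6-(3-acetoxypropyl)-6-methyl-5-(prop-1-en-2-yl)cyclohex-2-en-1-yl]-3-methylpentanoate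
Conditions: BF3·OEt2, Zn(OAc)2, Ac2O, 0 °C → rt
Reagents that add atoms: acetic anhydride, CC(=O)OC(C)=O
Why: Lewis-acid acetolytic fragmentation of the strained cyclobutyl ketone (nopinone-type ring opening) breaks the bridgehead–CMe2 bond: the tertiary cation loses a proton to give the isopropenyl group, the ketone is trapped as the Δ7 enol acetate and the silyl ether is exchanged for acetate, with C5 and C10 untouched.

**Step 6**
Reactants: 12 enol acetate
Product: 13 methyl (3S)-5-[(1S,2R,3R)-2-(3-hydroxypropyl)-2-methyl-6-oxo-3-(prop-1-en-2-yl)cyclohexyl]-3-methylpentanoate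
Conditions: K2CO3, MeOH, rt, 16 h
Reagents that add atoms: none
Why: Methanolysis (transesterification) of both acetates frees the C8 ketone and the primary alcohol, and the base epimerises C9 to the thermodynamic isomer with the side chain equatorial and cis to the C10 methyl (estimated about 4–5:1; the minor epimer is separated and re-equilibrated).

**Step 7**
Reactants: 13 keto alcohol
Product: 14 methyl (3S)-3-methyl-5-[(1S,2R,3R)-2-methyl-6-oxo-2-(3-oxopropyl)-3-(prop-1-en-2-yl)cyclohexyl]pentanoate
Conditions: TEMPO (10 mol%), PhI(OAc)2, CH2Cl2, rt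
Reagents that add atoms: none
Why: Oxoammonium (TEMPO/BAIB) oxidation takes the primary alcohol to the aldehyde and leaves the ketone, ester and alkene alone.

**Step 8**
Reactants: 14 keto aldehyde
Product: 15 methyl (3S)-5-[(1S,2R,3R)-2-[(3E)-3-(hydroxyimino)propyl]-2-methyl-6-oxo-3-(prop-1-en-2-yl)cyclohexyl]-3-methylpentanoate
Conditions: NH2OH·HCl, NaOAc, EtOH/H2O, 0 °C
Reagents that add atoms: hydroxylamine hydrochloride, Cl.NO
Why: Oxime condensation is much faster at the unhindered aldehyde than at the C8 ketone flanked by a tertiary centre.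

**Step 9**
Reactants: 15 aldoxime
Product: 18 methyl (13S)-8-oxo-17-nor-ent-labdan-15-oate with C3 and C18 joined as a 2-isoxazoline (C3=N–O–C18H2; trans-decalin; 4-CH3 and 10-CH3 cis), via hydroximoyl chloride 16 (not isolated), via nitrile oxide 17 (not isolated)
Conditions: aq. NaOCl, CH2Cl2, 0 °C → rt, 5 mM
Reagents that add atoms: none
Why: The nitrile oxide adds intramolecularly to the isopropenyl group in a 1,3-dipolar [3+2] cycloaddition that closes ring A trans-fused through a chair-like transition state; the fused isoxazoline needs the C18–O carbon quasi-eclipsed with C=N (equatorial), so the C4 methyl ends up axial and cis to the C10 methyl.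

**Step 10**
Reactants: 18 isoxazoline ketone
Product: 19 methyl (13S)-ent-labd-8(17)-en-15-oate with C3 and C18 joined as a 2-isoxazoline
Conditions: Ph3PCH3Br, KOt-Bu, THF/toluene, rt → 60 °C
Reagents that add atoms: methyltriphenylphosphonium bromide, C[P+](c1ccccc1)(c1ccccc1)c1ccccc1.[Br-]
Why: Wittig methylenation of the only free ketone installs the exocyclic C8=C17 alkene while the isoxazoline masks the C3 carbonyl; C9 is already in its thermodynamic configuration.

**Step 11**
Reactants: 19 methylene isoxazoline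
Product: 21 methyl (13S)-18-hydroxy-3-oxo-ent-labd-8(17)-en-15-oate, via hydroxy imine 20 (not isolated)
Conditions: Mo(CO)6, MeCN/H2O, 80 °C
Reagents that add atoms: water, O
Why: Molybdenum-mediated reductive N–O cleavage and in-situ imine hydrolysis unmask the β-hydroxy ketone without reducing the exocyclic alkene.

**Step 12**
Reactants: 21 β-hydroxy ketone
Product: 23 methyl (13S)-18-hydroxy-ent-labd-8(17)-en-15-oate, via tosylhydrazone 22 (not isolated)
Conditions: TsNHNH2, EtOH, 70 °C, evaporate; catecholborane, CHCl3, 0 °C → rt; NaOAc·3H2O, 60 °C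
Reagents that add atoms: none
Why: Kabalka reductive deoxygenation (hydroboration of the tosylhydrazone, then loss of sulfinate and N2) turns C3=O into CH2 under near-neutral conditions, avoiding the retro-aldol loss of C18 that a Wolff–Kishner reduction would risk.

**Step 13**
Reactants: 23 hydroxy ester; 24 (E)-4-acetoxycinnamic acid
Product: 25 methyl (13S)-18-[(E)-4-acetoxycinnamoyloxy]-ent-labd-8(17)-en-15-oate
Conditions: EDC·HCl, DMAP, CH2Cl2, rt
Reagents that add atoms: none
Why: Steglich esterification acylates the neopentyl primary alcohol; the E-alkene is bought and the phenol is masked as its acetate.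

**Step 14**
Reactants: 25 protected ester
Product: 26 (13S)-18-[(E)-4-hydroxycinnamoyloxy]-ent-labd-8(17)-en-15-oic acid, (4S,5S,9R,10S,13S), the target
Conditions: LiOH·H2O, THF/H2O, 0 °C → rt; then 1 M HCl
Reagents that add atoms: lithium hydroxide, [Li+].[OH-]
Why: Saponification cleaves the aryl acetate at once, and the resulting phenoxide deactivates the hindered neopentyl cinnamate, so only the unhindered methyl ester is hydrolysed further.

**Compound list**
1 | (1S,5S)-(−)-verbenone, 4,6,6-trimethylbicyclo[3.1.1]hept-3-en-2-one | O=C1C=C(C)[C@@H]2C[C@H]1C2(C)C | starting material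
2 | (3-bromopropoxy)(tert-butyl)dimethylsilane | BrCCCO[Si](C)(C)C(C)(C)C | starting material
3 | {3-[(tert-butyldimethylsilyl)oxy]propyl}magnesium bromide | Br[Mg]CCCO[Si](C)(C)C(C)(C)C | intermediate
4 | (1S,4R,5R)-4-{3-[(tert-butyldimethylsilyl)oxy]propyl}-4,6,6-trimethyl-2-(trimethylsilyloxy)bicyclo[3.1.1]hept-2-ene | C[Si](C)(C)OC1=C[C@](C)(CCCO[Si](C)(C)C(C)(C)C)[C@@H]2C[C@H]1C2(C)C | intermediate
5 | methyl hydrogen (R)-3-methylglutarate, (3R)-5-methoxy-3-methyl-5-oxopentanoic acid | COC(=O)C[C@H](C)CC(=O)O | starting material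
6 | (S)-5-hydroxy-3-methylpentanoic acid | OCC[C@H](C)CC(=O)O | intermediate
7 | (S)-4-methyltetrahydro-2H-pyran-2-one | C[C@H]1CCOC(=O)C1 | intermediate
8 | trimethylsilyl (R)-5-iodo-3-methylpentanoate | ICC[C@H](C)CC(=O)O[Si](C)(C)C | intermediate
9 | methyl (R)-5-iodo-3-methylpentanoate | ICC[C@H](C)CC(=O)OC | intermediate
10 | lithium enolate of the 4,4-disubstituted nopinone (from 4) | [Li]OC1=C[C@](C)(CCCO[Si](C)(C)C(C)(C)C)[C@@H]2C[C@H]1C2(C)C | intermediate
11 | methyl (3S)-5-[(1S,3R,4R,5R)-4-{3-[(tert-butyldimethylsilyl)oxy]propyl}-4,6,6-trimethyl-2-oxobicyclo[3.1.1]hept-3-yl]-3-methylpentanoate | O=C1[C@H](CC[C@H](C)CC(=O)OC)[C@](C)(CCCO[Si](C)(C)C(C)(C)C)[C@@H]2C[C@H]1C2(C)C | intermediate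
12 | methyl (3S)-5-[(1R,5R,6R)-2-acetoxy-6-(3-acetoxypropyl)-6-methyl-5-(prop-1-en-2-yl)cyclohex-2-en-1-yl]-3-methylpentanoate | CC(=O)OC1=CC[C@H](C(C)=C)[C@@](C)(CCCOC(C)=O)[C@H]1CC[C@H](C)CC(=O)OC | intermediate
13 | methyl (3S)-5-[(1S,2R,3R)-2-(3-hydroxypropyl)-2-methyl-6-oxo-3-(prop-1-en-2-yl)cyclohexyl]-3-methylpentanoate | O=C1CC[C@H](C(C)=C)[C@@](C)(CCCO)[C@@H]1CC[C@H](C)CC(=O)OC | intermediate
14 | methyl (3S)-3-methyl-5-[(1S,2R,3R)-2-methyl-6-oxo-2-(3-oxopropyl)-3-(prop-1-en-2-yl)cyclohexyl]pentanoate | O=C1CC[C@H](C(C)=C)[C@@](C)(CCC=O)[C@@H]1CC[C@H](C)CC(=O)OC | intermediate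
15 | methyl (3S)-5-[(1S,2R,3R)-2-[(3E)-3-(hydroxyimino)propyl]-2-methyl-6-oxo-3-(prop-1-en-2-yl)cyclohexyl]-3-methylpentanoate | O=C1CC[C@H](C(C)=C)[C@@](C)(CC/C=N/O)[C@@H]1CC[C@H](C)CC(=O)OC | intermediate
16 | hydroximoyl chloride of 15 (3-chloro-3-(hydroxyimino)propyl chain) | O=C1CC[C@H](C(C)=C)[C@@](C)(CCC(Cl)=NO)[C@@H]1CC[C@H](C)CC(=O)OC | intermediate
17 | nitrile oxide of 15 | O=C1CC[C@H](C(C)=C)[C@@](C)(CCC#[N+][O-])[C@@H]1CC[C@H](C)CC(=O)OC | intermediate
18 | methyl (13S)-8-oxo-17-nor-ent-labdan-15-oate 3,18-isoxazoline (C3=N–O–C18H2) | O=C1CC[C@@H]2[C@@]3(C)CON=C3CC[C@@]2(C)[C@@H]1CC[C@H](C)CC(=O)OC | intermediate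
19 | methyl (13S)-ent-labd-8(17)-en-15-oate 3,18-isoxazoline | C=C1CC[C@@H]2[C@@]3(C)CON=C3CC[C@@]2(C)[C@@H]1CC[C@H](C)CC(=O)OC | intermediate
20 | methyl (13S)-18-hydroxy-3-imino-ent-labd-8(17)-en-15-oate | C=C1CC[C@@H]2[C@@](C)(CO)C(=N)CC[C@@]2(C)[C@@H]1CC[C@H](C)CC(=O)OC | intermediate
21 | methyl (13S)-18-hydroxy-3-oxo-ent-labd-8(17)-en-15-oate | C=C1CC[C@@H]2[C@@](C)(CO)C(=O)CC[C@@]2(C)[C@@H]1CC[C@H](C)CC(=O)OC | intermediate
22 | tosylhydrazone of 21 | C=C1CC[C@@H]2[C@@](C)(CO)C(=NNS(=O)(=O)c3ccc(C)cc3)CC[C@@]2(C)[C@@H]1CC[C@H](C)CC(=O)OC | intermediate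
23 | methyl (13S)-18-hydroxy-ent-labd-8(17)-en-15-oate (CH2OH equatorial, trans to the C10 methyl) | C=C1CC[C@@H]2[C@@](C)(CO)CCC[C@@]2(C)[C@@H]1CC[C@H](C)CC(=O)OC | intermediate
24 | (E)-4-acetoxycinnamic acid | CC(=O)Oc1ccc(/C=C/C(=O)O)cc1 | starting material
25 | methyl (13S)-18-[(E)-4-acetoxycinnamoyloxy]-ent-labd-8(17)-en-15-oate | C=C1CC[C@@H]2[C@@](C)(COC(=O)/C=C/c3ccc(OC(C)=O)cc3)CCC[C@@]2(C)[C@@H]1CC[C@H](C)CC(=O)OC | intermediate
26 | (13S)-18-[(E)-4-hydroxycinnamoyloxy]-ent-labd-8(17)-en-15-oic acid, (4S,5S,9R,10S,13S) | C=C1CC[C@@H]2[C@@](C)(COC(=O)/C=C/c3ccc(O)cc3)CCC[C@@]2(C)[C@@H]1CC[C@H](C)CC(=O)O | target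

**Totals**
Total step count: 14. Longest linear sequence: 13 steps (5 → 7 → 9 → 11 → … → 26; from verbenone it is 12).

**Steps most likely to fail, with fallbacks**

Step 4 (alkylation of a hindered enolate next to a quaternary carbon with an unactivated iodide). The fallback sets out from 4 and 9 and returns at 11. Kornblum oxidation of 9 (DMSO, NaHCO3) gives methyl (S)-3-methyl-5-oxopentanoate F1. A TiCl4-mediated Mukaiyama aldol addition of 4 to this aldehyde gives the β-hydroxy ketone F2. Mesylation and DBU elimination give the exocyclic enone F3. Hydrogenation (H2, Pd/C), which is safe here because no other alkene is present, gives 11 as C9 epimers that step 6 equilibrates.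

Step 9 (six-membered ring closure onto a 1,1-disubstituted alkene; nitrile oxide dimerisation or poor facial selectivity at C4). The fallback sets out from 13 and returns at 18. Appel iodination (I2, PPh3, imidazole) gives the primary iodide F4. NaNO2 with phloroglucinol in DMSO gives the nitro compound F5. TMSCl/Et3N turns this into a silyl nitronate, a bulkier and slower dipole that does not dimerise, which cyclises to the N-silyloxy isoxazolidine F6. TsOH then eliminates the silanol to give 18.

Step 12 (hydrazone formation and reduction at a ketone flanked by the quaternary C4). The fallback sets out from 21 and returns at 23. NaBH4 reduction gives the 3,18-diol F7. Thiocarbonyldiimidazole closes the cyclic thionocarbonate F8. Barton deoxygenation (Bu3SnH, AIBN, toluene, reflux) cleaves the C3–O bond through the more stable secondary radical, and mild K2CO3/MeOH hydrolysis of the residual C18 thiocarbonate gives 23.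

**Further compounds**
F1 | step 4 | methyl (S)-3-methyl-5-oxopentanoate | O=CC[C@H](C)CC(=O)OC
F2 | step 4 | aldol adduct of 4 and F1 (β-hydroxy ketone, mixture at the two new centres) | O=C1C(C(O)C[C@H](C)CC(=O)OC)[C@](C)(CCCO[Si](C)(C)C(C)(C)C)[C@@H]2C[C@H]1C2(C)C
F3 | step 4 | exocyclic enone from F2 (3-alkylidene nopinone) | O=C1C(=CC[C@H](C)CC(=O)OC)[C@](C)(CCCO[Si](C)(C)C(C)(C)C)[C@@H]2C[C@H]1C2(C)C
F4 | step 9 | methyl (3S)-5-[(1S,2R,3R)-2-(3-iodopropyl)-2-methyl-6-oxo-3-(prop-1-en-2-yl)cyclohexyl]-3-methylpentanoate | O=C1CC[C@H](C(C)=C)[C@@](C)(CCCI)[C@@H]1CC[C@H](C)CC(=O)OC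
F5 | step 9 | methyl (3S)-3-methyl-5-[(1S,2R,3R)-2-methyl-2-(3-nitropropyl)-6-oxo-3-(prop-1-en-2-yl)cyclohexyl]pentanoate | O=C1CC[C@H](C(C)=C)[C@@](C)(CCC[N+](=O)[O-])[C@@H]1CC[C@H](C)CC(=O)OC
F6 | step 9 | N-(trimethylsilyloxy)isoxazolidine corresponding to 18 (C3 sp3, configuration there not fixed) | O=C1CC[C@@H]2[C@@]3(C)CON(O[Si](C)(C)C)C3CC[C@@]2(C)[C@@H]1CC[C@H](C)CC(=O)OC
F7 | step 12 | methyl (13S)-3,18-dihydroxy-ent-labd-8(17)-en-15-oate (C3 epimers) | C=C1CC[C@@H]2[C@@](C)(CO)C(O)CC[C@@]2(C)[C@@H]1CC[C@H](C)CC(=O)OC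
F8 | step 12 | 3,18-cyclic thionocarbonate of F7 | C=C1CC[C@@H]2[C@@]3(C)COC(=S)OC3CC[C@@]2(C)[C@@H]1CC[C@H](C)CC(=O)OC
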